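## The problem

The target 20 is a 1,3-diacylglycerol: one primary oxygen carries an acetyl group, the other the acyl group of ent-labd-8-en-15-oic acid, and the secondary hydroxyl is free. The carbon skeleton is a trans-decalin (ring A: C1–C5 and C10, gem-dimethyl on C4; ring B: C5–C10) whose only unsaturation is the tetrasubstituted C8=C9 alkene, which carries the C8 methyl group and, on C9, the chain C11–C15. There are four stereocentres: C5 and C10 (both R, trans fusion of the ent series), C13 in the chain (R) and the glycerol carbinol carbon (R). C5 and C10 are neighbours, so one can direct the other, but C13 is insulated from the ring by C11 and C12 and the glycerol carbon lies beyond the ester, so each of these two must come from its own enantiopure source. The hard bonds are those around quaternary C10 and the C9–C11 bond, which joins the chain to an alkene carbon wedged between C10 and the C8 methyl group. The fragile parts are the 2-hydroxy-1,3-diester, whose acyl groups wander round the glycerol under acid, base or heat and thereby erode its configuration, and the tetrasubstituted alkene, which strong acid can shift; the glyceride therefore belongs at the very end. The enabling feature is that ring B, C5, C4 with both methyl groups and an oxidised C9 next to a methyl-bearing C8 are the carbon framework of carvone: the isopropenyl-bearing carbon is C5, the isopropenyl group is C4 with its methyls, the enone is a masked C8=C9 alkene with a handle on C9, and the α′-CH2 is C10. Only C1–C3 and the C10 methyl are missing, and the isopropenyl group is a latent tertiary C4 radical that can reach a three-carbon acceptor hung on C10.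

## Retrosynthesis

**Glyceride.** The acetyl C–O bond on the primary oxygen is cut first (20 ⇒ diol 19), the 1,2-diol is re-closed as an acetonide (19 ⇒ 18), and the C15–O ester bond is cut (18 ⇒ acid 16 + (S)-solketal 17). This places the migration-prone glyceride last. Compound 17 brings the glycerol stereocentre with its two primary oxygens already differentiated, whereas acylating a preformed monoacetin would need an enantiopure 1-acetylglycerol that itself scrambles. The precursor 16 is a robust hydrocarbon acid with one stereocentre fewer. The forward steps must esterify without harsh base, open the dioxolane under acid mild enough for the alkene and for the acyl group to stay put, and acetylate the primary hydroxyl only.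

**Sulfone and ester.** Acid 16 comes from methyl ester 15 by hydrolysis, and 15 from sulfone 14 by replacing C2–H with C2–SO2Ph. The sulfone is the activating group that ring A closure needs. It is carried to this point because it is inert to hydride, triflation and organozinc chemistry, while its reductive removal would not spare an enone or an enol triflate. In 14 only an isolated alkene and a methyl ester stand beside it. The forward step is a single-electron desulfonylation in methanol.

**C9–C11.** Cutting this bond (14 ⇒ alkenyl triflate 9 + alkylzinc iodide 13) separates ring from chain at the only sp2–sp3 bond. The chain stereocentre C13 then sits in a five-carbon piece that traces through iodide 12 and hydroxy ester 11 to commercial monomethyl (R)-3-methylglutarate 10, whose ester end becomes C15 and whose acid end becomes C11. A cut at C11–C12 or C12–C13 would need a homologated decalin electrophile and a less accessible four-carbon chiral piece. The forward reaction is a cross-coupling at an alkenyl carbon flanked by quaternary C10 and the C8 methyl group, with an ester-tolerant nucleophile.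

**Enol triflate.** Triflate 9 is the O-sulfonylated enolate obtained by conjugate hydride addition to enone 7. Because C10 is quaternary, the C8=C9 enolate is the only one possible, so the position of the alkene in the target is fixed by the enone. The forward step needs 1,4- rather than 1,2-delivery of hydride.

**C3–C4 (key).** Cutting this bond in 7 opens ring A and gives monocyclic 6, in which C4 is an isopropenyl carbon and C1–C3 is a 2-(phenylsulfonyl)allyl group on C10. Against closing C1–C2 or C2–C3 (for example by metathesis), this cut makes the bond to the fully substituted C4 with both methyls already in place. Against a cationic closure of the same bond, it leaves the enone untouched and gives no alkene isomers. The precursor has one ring and no new stereocentre at the fusion. The forward step must generate the C4 radical selectively at the isopropenyl group and close 6-endo.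

**C10 substituents.** The C10–C1 bond (6 ⇒ 6-methylcarvone 3 + bromide 4) and the C10–CH3 bond (3 ⇒ (S)-carvone 1) are cut as enolate alkylations. The order matters: the group introduced second enters anti to the isopropenyl group, so methyl first and the sulfonylallyl group second puts C1 trans to C4, as the trans-decalin requires.

## Roads not taken

**Alternative 1: intramolecular Diels–Alder closing both rings.** The cut is C5–C10 and C8–C9 at once. The acyclic imide A1, (R)-4-benzyl-3-[(2E,8E,10E)-3,7,7-trimethyldodeca-2,8,10-trienoyl]oxazolidin-2-one, would cyclise under Me2AlCl to the trans-fused cycloadduct A2.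

- Merits: both rings, quaternary C10 and the ring fusion are made in one step from an open chain, the absolute configuration comes from a recoverable auxiliary, and C11 arrives as a carbonyl carbon. In bonds and rings per step this road is clearly better than the chosen one.
- Weak points: the C5–C10 bond must form between a neopentyl diene terminus and a β,β-disubstituted dienophile. Two of the four stereocentres set in A2 (C8, C9) are sp2 carbons in 20, so that investment is discarded. The alkene of A2 lies at C6=C7 and must be hydrogenated, after which C8=C9 has to be introduced by dehydrogenation next to a hindered C9. The chain C12–C15 with C13 still has to be built from C11, and A1 itself needs three alkenes of defined geometry.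
- Comparison: against the better ring economy, the chosen plan takes ring B, C5 and the correct oxidation pattern at C8/C9 from carvone and places the alkene regiospecifically through an enolate.

**Alternative 2: titanium carbonyl coupling to form C8=C9.** The cut is the C8=C9 alkene itself. The seco-diketone A3, 15-(tert-butyldimethylsilyloxy)-8,9-seco-ent-labdane-8,9-dione, would be closed by low-valent titanium from TiCl3 and Zn(Cu) to the silyl ether A4 of ent-labd-8-en-15-ol.

- Merits: the most congested bond of the molecule is made intramolecularly with the whole chain already attached, so the hindered cross-coupling of the chosen route is avoided altogether. In this respect the alternative is the safer plan.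
- Weak points: A3 contains a cyclohexane with vicinal C5 and C10 stereocentres, the latter quaternary and acylated by a chain that already holds C13; making it enantiopure would take many steps. C15 must travel as a silyl ether because an ester would not survive excess low-valent titanium, so desilylation and oxidation are needed to reach 16. The coupling also needs a large excess of titanium.
- Comparison: the chosen plan reaches its coupling partner 9 in four steps from 1 and has a fallback for the union; it accepts a harder coupling for a much shorter approach.

**Alternative 3: one-carbon ring expansion of a trans-hydrindanone.** The cut removes C8 with its methyl group from ring B. The hydrindanone A5, (3aR,7aR)-4,4,7a-trimethyloctahydro-1H-inden-1-one, would react with diazoethane under Sc(OTf)3 catalysis, the C7 methylene migrating, to give the decalone A6.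

- Merits: A6 has the C9 carbonyl with a single enolisable position, so the same enolate triflation and coupling as in the chosen route would follow, and no sulfonyl group has to be removed later. The late stage is one step shorter than in the chosen plan.
- Weak points: A5 is a strained trans-hydrindanone with an angular methyl next to a gem-dimethyl carbon and is not a commodity. The carbonyl that must accept diazoethane is neopentyl. Migration of C7 rather than quaternary C10 is expected but not guaranteed, a second insertion can follow, and diazoethane must be prepared fresh and handled as a hazard.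
- Comparison: both plans face the same C9–C11 coupling, so the choice rests on access to the bicyclic ketone. The chosen plan uses an inexpensive terpene and three steps to 7, and pays for it with one desulfonylation.

Key step: step 3

Assumption: 3-bromo-2-(phenylsulfonyl)prop-1-ene (4) is taken to be a purchasable allylating reagent, like the other four starting materials.

## Route

Step 1
Reactants: 1 (S)-(+)-carvone
Product: 3 trans-6-methylcarvone [(5S,6R)-2,6-dimethyl-5-(prop-1-en-2-yl)cyclohex-2-en-1-one; major C6 epimer], via lithium dienolate 2 (not isolated)
Conditions: LiN(i-Pr)2, THF, −78 °C; MeI, −78 → 0 °C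
Reagents that add atoms: iodomethane, CI
Why: Kinetic deprotonation at the α′-CH2 gives the cross-conjugated dienolate, which is C-methylated (enolate alkylation); the C6 epimer composition is irrelevant because this carbon is planarised again in step 2.

Step 2
Reactants: 3 trans-6-methylcarvone; 4 3-bromo-2-(phenylsulfonyl)prop-1-ene
Product: 6 (5R,6R)-2,6-dimethyl-6-[2-(phenylsulfonyl)prop-2-en-1-yl]-5-(prop-1-en-2-yl)cyclohex-2-en-1-one, via lithium enolate 5 (not isolated)
Conditions: LiN(i-Pr)2, THF, −78 → 0 °C; then addition to 4, THF, −78 °C → rt
Reagents that add atoms: none
Why: Enolate alkylation in which direct SN2 and SN2′ addition–elimination on the bromomethyl vinyl sulfone give the same constitution; the electrophile should enter anti to the neighbouring isopropenyl group, which sets quaternary C10 with the sulfonylallyl group trans to isopropenyl (the descriptor at C5 changes from S to R by priority only).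

Step 3
Reactants: 6 (5R,6R)-2,6-dimethyl-6-[2-(phenylsulfonyl)prop-2-en-1-yl]-5-(prop-1-en-2-yl)cyclohex-2-en-1-one
Product: 7 (4aR,7R,8aR)-2,5,5,8a-tetramethyl-7-(phenylsulfonyl)-4a,5,6,7,8,8a-hexahydronaphthalen-1(4H)-one
Conditions: Fe(acac)3 (30 mol %), PhSiH3, EtOH/(CH2OH)2 (5:1), high dilution, 60 °C, Ar
Reagents that add atoms: none
Why: Fe(acac)3 and PhSiH3 in ethanol form an iron hydride that transfers a hydrogen atom to the terminal CH2 of the electron-rich isopropenyl group, giving the tertiary C4 radical with both geminal methyl groups in place. This nucleophilic radical adds to the unsubstituted CH2 terminus (C3) of the vinyl sulfone in a Giese addition that forms C3–C4; the α-sulfonyl radical at C2 is reduced by divalent iron and protonated by ethanol, which returns trivalent iron. The closest known reaction type is the iron-hydride reductive coupling of unactivated alkenes with acceptor alkenes, including intramolecular cases that create quaternary carbons. Ring A closes in the 6-endo-trig mode through a chair-like arrangement in which the C5–C4 and C10–C1 bonds are both equatorial on the carvone ring, so the trans fusion follows from the trans relationship fixed in step 2 and no fusion stereocentre is made or touched. The only new stereocentre is C2 (position 7 of the name), set when hydrogen is delivered to the α-sulfonyl centre; the equatorial sulfone, clear of the axial methyl groups on C4 and C10, is the expected and thermodynamically favoured epimer, and since the C–S bond is cut in step 8 either epimer serves. The step needs hydrogen-atom transfer to the isopropenyl group and not to the enone or the vinyl sulfone, which the preference of the metal hydride for electron-rich 1,1-disubstituted alkenes secures. It also needs 6-endo rather than 5-exo attack, which is secured because the inner acceptor carbon is fully substituted and polarity-mismatched and 5-exo closure would leave an unstabilised primary radical.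

Step 4
Reactants: 7 (4aR,7R,8aR)-2,5,5,8a-tetramethyl-7-(phenylsulfonyl)-4a,5,6,7,8,8a-hexahydronaphthalen-1(4H)-one
Product: 9 (4aR,7R,8aR)-2,5,5,8a-tetramethyl-7-(phenylsulfonyl)-3,4,4a,5,6,7,8,8a-octahydronaphthalen-1-yl trifluoromethanesulfonate, via lithium enolate 8 (not isolated)
Conditions: LiBH(s-Bu)3 (L-Selectride), THF, −78 °C; PhNTf2, −78 °C → rt
Reagents that add atoms: N-phenylbis(trifluoromethanesulfonimide), O=S(=O)(N(c1ccccc1)S(=O)(=O)C(F)(F)F)C(F)(F)F
Why: Conjugate hydride reduction is expected because the C9 carbonyl is shielded by quaternary C10 while the β-carbon C7 is an unsubstituted ring CH; the resulting enolate, the only one possible at C9, is trapped on oxygen as the enol triflate, and the sulfone is inert to both reagents.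

Step 5
Reactants: 10 monomethyl (R)-3-methylglutarate [(3R)-5-methoxy-3-methyl-5-oxopentanoic acid]
Product: 11 methyl (3R)-5-hydroxy-3-methylpentanoate
Conditions: BH3·SMe2, THF, 0 °C → rt; MeOH quench, cold neutral work-up
Reagents that add atoms: none
Why: Borane reduces the carboxylic acid chemoselectively in the presence of the methyl ester; the stereocentre is not involved, and a cold neutral work-up avoids lactonisation of the δ-hydroxy ester.

Step 6
Reactants: 11 methyl (3R)-5-hydroxy-3-methylpentanoate
Product: 12 methyl (3S)-5-iodo-3-methylpentanoate
Conditions: I2, PPh3, imidazole, CH2Cl2, 0 °C → rt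
Reagents that add atoms: iodine, II
Why: Appel-type iodination of a primary alcohol by SN2 displacement of the oxyphosphonium group; no bond to C3 is broken, and the descriptor changes from R to S only because iodine raises the priority of that arm.

Step 7
Reactants: 9 (4aR,7R,8aR)-2,5,5,8a-tetramethyl-7-(phenylsulfonyl)-3,4,4a,5,6,7,8,8a-octahydronaphthalen-1-yl trifluoromethanesulfonate; 12 methyl (3S)-5-iodo-3-methylpentanoate
Product: 14 methyl (3R)-3-methyl-5-[(4aR,7R,8aR)-2,5,5,8a-tetramethyl-7-(phenylsulfonyl)-3,4,4a,5,6,7,8,8a-octahydronaphthalen-1-yl]pentanoate, via alkylzinc iodide 13 (not isolated)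
Conditions: 12, Zn dust (activated with BrCH2CH2Br and Me3SiCl), LiCl, THF, 40 °C; then 9, Pd(OAc)2 (5 mol %), SPhos (10 mol %), THF/NMP, 60 °C
Reagents that add atoms: none
Why: Zinc inserts into the primary C–I bond with tolerance of the ester, and Negishi coupling joins C11 to C9 after oxidative addition of zerovalent palladium to the alkenyl triflate; the bulky dialkylbiarylphosphine is chosen to speed reductive elimination at the hindered alkenylpalladium over β-hydride elimination, and C13 is not involved.

Step 8
Reactants: 14 methyl (3R)-3-methyl-5-[(4aR,7R,8aR)-2,5,5,8a-tetramethyl-7-(phenylsulfonyl)-3,4,4a,5,6,7,8,8a-octahydronaphthalen-1-yl]pentanoate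
Product: 15 methyl (3R)-3-methyl-5-[(4aR,8aR)-2,5,5,8a-tetramethyl-3,4,4a,5,6,7,8,8a-octahydronaphthalen-1-yl]pentanoate (methyl ent-labd-8-en-15-oate)
Conditions: Na(Hg) (6% sodium amalgam), Na2HPO4, MeOH/THF, −20 °C → rt
Reagents that add atoms: none
Why: Reductive desulfonylation by electron transfer: the sulfone radical anion loses benzenesulfinate and the C2 radical is reduced and protonated; the isolated tetrasubstituted alkene and the methyl ester (in buffered methanol) are inert, and the one stereocentre absent from the target disappears.

Step 9
Reactants: 15 methyl ent-labd-8-en-15-oate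
Product: 16 (3R)-3-methyl-5-[(4aR,8aR)-2,5,5,8a-tetramethyl-3,4,4a,5,6,7,8,8a-octahydronaphthalen-1-yl]pentanoic acid (ent-labd-8-en-15-oic acid)
Conditions: LiOH·H2O, THF/MeOH/H2O, 40 °C; then 1 M HCl, 0 °C
Reagents that add atoms: lithium hydroxide, [Li+].[OH-]
Why: Saponification of an unhindered methyl ester; C13 is β to the carboxyl group and cannot epimerise, and brief cold acidification leaves the alkene in place.

Step 10
Reactants: 16 ent-labd-8-en-15-oic acid; 17 (S)-solketal [(4S)-2,2-dimethyl-1,3-dioxolan-4-yl]methanol
Product: 18 [(4R)-2,2-dimethyl-1,3-dioxolan-4-yl]methyl (3R)-3-methyl-5-[(4aR,8aR)-2,5,5,8a-tetramethyl-3,4,4a,5,6,7,8,8a-octahydronaphthalen-1-yl]pentanoate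
Conditions: EDC·HCl, DMAP (cat.), CH2Cl2, 0 °C → rt
Reagents that add atoms: none
Why: Steglich esterification of a primary alcohol under near-neutral conditions; the stereocentre of 17 is untouched and its descriptor changes from S to R by priority only.

Step 11
Reactants: 18 acetonide ester
Product: 19 (2R)-2,3-dihydroxypropyl (3R)-3-methyl-5-[(4aR,8aR)-2,5,5,8a-tetramethyl-3,4,4a,5,6,7,8,8a-octahydronaphthalen-1-yl]pentanoate
Conditions: Amberlyst-15 (H+ resin), MeOH/H2O (19:1), 0 °C → rt; filtration, concentration below 25 °C
Reagents that add atoms: none
Why: Acid-catalysed acetal hydrolysis; a solid acid removed by filtration, low temperature and no basic wash are chosen to keep the acyl group on the primary oxygen, and these conditions are too mild to protonate the tetrasubstituted alkene.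

Step 12
Reactants: 19 monoacylglycerol
Product: 20 (2R)-3-(acetyloxy)-2-hydroxypropyl (3R)-3-methyl-5-[(4aR,8aR)-2,5,5,8a-tetramethyl-3,4,4a,5,6,7,8,8a-octahydronaphthalen-1-yl]pentanoate (target)
Conditions: AcCl (1.05 equiv), 2,4,6-collidine, CH2Cl2, −78 °C; rapid chromatography on neutral silica
Reagents that add atoms: acetyl chloride, CC(=O)Cl
Why: Primary-selective acylation of a 1,2-diol by an acid chloride with a hindered pyridine base at low temperature; the secondary hydroxyl between two acyloxymethyl groups reacts more slowly, and the cold, weakly basic medium gives acyl migration little opportunity.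

## Compound list

1 | (S)-(+)-carvone | CC1=CC[C@@H](CC1=O)C(C)=C | starting material
2 | lithium dienolate of 1 | CC1=CC[C@@H](C=C1O[Li])C(C)=C | intermediate (not isolated)
3 | trans-6-methylcarvone, (5S,6R)-2,6-dimethyl-5-(prop-1-en-2-yl)cyclohex-2-en-1-one (major C6 epimer; the minor epimer converges in step 2) | O=C1C(C)=CC[C@H](C(C)=C)[C@H]1C | intermediate
4 | 3-bromo-2-(phenylsulfonyl)prop-1-ene | C=C(CBr)S(=O)(=O)c1ccccc1 | starting material
5 | lithium enolate of 3 | [Li]OC1=C(C)[C@@H](C(C)=C)CC=C1C | intermediate (not isolated)
6 | (5R,6R)-2,6-dimethyl-6-[2-(phenylsulfonyl)prop-2-en-1-yl]-5-(prop-1-en-2-yl)cyclohex-2-en-1-one (sulfonylallyl trans to isopropenyl) | O=C1C(C)=CC[C@H](C(C)=C)[C@]1(CC(=C)S(=O)(=O)c2ccccc2)C | intermediate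
7 | (4aR,7R,8aR)-2,5,5,8a-tetramethyl-7-(phenylsulfonyl)-4a,5,6,7,8,8a-hexahydronaphthalen-1(4H)-one (trans-decalin, equatorial sulfone on C2 of the labdane numbering) | O=C1C(C)=CC[C@@H]2C(C)(C)C[C@@H](S(=O)(=O)c3ccccc3)C[C@@]12C | intermediate
8 | lithium enolate from conjugate reduction of 7 | [Li]OC1=C(C)CC[C@@H]2C(C)(C)C[C@@H](S(=O)(=O)c3ccccc3)C[C@@]12C | intermediate (not isolated)
9 | (4aR,7R,8aR)-2,5,5,8a-tetramethyl-7-(phenylsulfonyl)-3,4,4a,5,6,7,8,8a-octahydronaphthalen-1-yl trifluoromethanesulfonate | O=S(=O)(OC1=C(C)CC[C@@H]2C(C)(C)C[C@@H](S(=O)(=O)c3ccccc3)C[C@@]12C)C(F)(F)F | intermediate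
10 | monomethyl (R)-3-methylglutarate, (3R)-5-methoxy-3-methyl-5-oxopentanoic acid | COC(=O)C[C@H](C)CC(=O)O | starting material
11 | methyl (3R)-5-hydroxy-3-methylpentanoate | COC(=O)C[C@H](C)CCO | intermediate
12 | methyl (3S)-5-iodo-3-methylpentanoate | COC(=O)C[C@H](C)CCI | intermediate
13 | [(3S)-5-methoxy-3-methyl-5-oxopentyl]zinc iodide | COC(=O)C[C@H](C)CC[Zn]I | intermediate (not isolated)
14 | methyl (3R)-3-methyl-5-[(4aR,7R,8aR)-2,5,5,8a-tetramethyl-7-(phenylsulfonyl)-3,4,4a,5,6,7,8,8a-octahydronaphthalen-1-yl]pentanoate | COC(=O)C[C@H](C)CCC1=C(C)CC[C@@H]2C(C)(C)C[C@@H](S(=O)(=O)c3ccccc3)C[C@@]12C | intermediate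
15 | methyl (3R)-3-methyl-5-[(4aR,8aR)-2,5,5,8a-tetramethyl-3,4,4a,5,6,7,8,8a-octahydronaphthalen-1-yl]pentanoate (methyl ent-labd-8-en-15-oate) | COC(=O)C[C@H](C)CCC1=C(C)CC[C@@H]2C(C)(C)CCC[C@@]12C | intermediate
16 | (3R)-3-methyl-5-[(4aR,8aR)-2,5,5,8a-tetramethyl-3,4,4a,5,6,7,8,8a-octahydronaphthalen-1-yl]pentanoic acid (ent-labd-8-en-15-oic acid) | OC(=O)C[C@H](C)CCC1=C(C)CC[C@@H]2C(C)(C)CCC[C@@]12C | intermediate
17 | (S)-solketal, [(4S)-2,2-dimethyl-1,3-dioxolan-4-yl]methanol | CC1(C)OC[C@H](CO)O1 | starting material
18 | [(4R)-2,2-dimethyl-1,3-dioxolan-4-yl]methyl (3R)-3-methyl-5-[(4aR,8aR)-2,5,5,8a-tetramethyl-3,4,4a,5,6,7,8,8a-octahydronaphthalen-1-yl]pentanoate | CC1(C)OC[C@H](COC(=O)C[C@H](C)CCC2=C(C)CC[C@@H]3C(C)(C)CCC[C@@]23C)O1 | intermediate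
19 | (2R)-2,3-dihydroxypropyl (3R)-3-methyl-5-[(4aR,8aR)-2,5,5,8a-tetramethyl-3,4,4a,5,6,7,8,8a-octahydronaphthalen-1-yl]pentanoate | OC[C@@H](O)COC(=O)C[C@H](C)CCC1=C(C)CC[C@@H]2C(C)(C)CCC[C@@]12C | intermediate
20 | (2R)-3-(acetyloxy)-2-hydroxypropyl (3R)-3-methyl-5-[(4aR,8aR)-2,5,5,8a-tetramethyl-3,4,4a,5,6,7,8,8a-octahydronaphthalen-1-yl]pentanoate | CC(=O)OC[C@@H](O)COC(=O)C[C@H](C)CCC1=C(C)CC[C@@H]2C(C)(C)CCC[C@@]12C | target

## Step count and risks

Total: 12 steps. Longest linear sequence: 10 steps from 1 (steps 1, 2, 3, 4, 7, 8, 9, 10, 11, 12); the chain branch (steps 5 and 6) joins at step 7.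

**Step 3 (key step).** The C4 radical may be quenched by hydrogen-atom donation, giving net hydrogenation of the isopropenyl group, before it reaches C3. The acceptor carbon lies next to quaternary C10 and closure needs the conformer with the C10 methyl axial; hydrogen-atom transfer to the vinyl sulfone would add to the loss. The fallback generates the same radical by halogen-atom abstraction, with the hydride concentration under control. It sets out from 6: Markovnikov addition of HBr (HBr in AcOH, 0 °C) to the isopropenyl group should give the tertiary bromide (5S,6R)-5-(2-bromopropan-2-yl)-2,6-dimethyl-6-[2-(phenylsulfonyl)prop-2-en-1-yl]cyclohex-2-en-1-one F1. Slow addition of Bu3SnH and AIBN in benzene at 80 °C then effects the tin-hydride Giese cyclisation, and the route is rejoined at 7.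

**Step 2.** Enolate 5, or the diisopropylamine set free, may add to the vinyl sulfone of product 6, and reagent 4 may oligomerise under the basic conditions, so that conversion to 6 stalls; erosion of facial selectivity is the lesser worry. The fallback installs the acceptor in two stages and sets out from 3. Alkylation of enolate 5 with 2,3-dibromopropene, a simple SN2 electrophile, should give (5R,6R)-6-(2-bromoprop-2-en-1-yl)-2,6-dimethyl-5-(prop-1-en-2-yl)cyclohex-2-en-1-one F2. Coupling of the alkenyl bromide with PhSO2Na (Pd2(dba)3, Xantphos, Cs2CO3, toluene, 80 °C) then gives the vinyl sulfone, and the route is rejoined at 6.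

**Step 7.** Transmetalation and reductive elimination at an alkenylpalladium flanked by quaternary C10 and the C8 methyl group may be so slow that β-hydride elimination and protodezincation of 13, and cleavage of the triflate, outrun the coupling. The fallback gives up the preformed organozinc and the palladium cycle. It sets out from 9 and 12, which are joined directly by nickel-catalysed reductive cross-electrophile coupling (NiBr2(dme), 4,4′-di-tert-butyl-2,2′-bipyridine, Zn dust, DMA, rt). Here the alkyl partner arrives as a primary radical and is captured by the alkenylnickel intermediate, a step less sensitive to crowding than transmetalation. The route is rejoined at 14 and no new compound is made (F0).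

**Step 11.** Under the acid that opens the dioxolane, the acyl group may migrate from the primary to the secondary oxygen and on round the glycerol, which scrambles the regiochemistry and erodes the configuration of the glycerol carbon. The same process threatens diol 19 during step 12 and its purification. The fallback avoids both the acetal and the free diol and sets out from acid 16. (S)-Glycidyl acetate, (2S)-oxiran-2-ylmethyl acetate F3, is prepared from (R)-glycidol with Ac2O and pyridine. It is opened at its terminal carbon by 16 under catalysis by [N,N′-bis(3,5-di-tert-butylsalicylidene)-1,2-cyclohexanediaminato]cobalt acetate, a trivalent cobalt complex, with i-Pr2NEt at rt, a carboxylic acid epoxide opening known for glycidyl derivatives. The epoxide carbon keeps its configuration, and the route is rejoined directly at 20, bypassing 18 and 19.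

## Further compounds

F1 | step 3 | (5S,6R)-5-(2-bromopropan-2-yl)-2,6-dimethyl-6-[2-(phenylsulfonyl)prop-2-en-1-yl]cyclohex-2-en-1-one | O=C1C(C)=CC[C@H](C(C)(C)Br)[C@]1(CC(=C)S(=O)(=O)c2ccccc2)C
F2 | step 2 | (5R,6R)-6-(2-bromoprop-2-en-1-yl)-2,6-dimethyl-5-(prop-1-en-2-yl)cyclohex-2-en-1-one | O=C1C(C)=CC[C@H](C(C)=C)[C@]1(CC(Br)=C)C
F0 | step 7 | none | none
F3 | step 11 | (S)-glycidyl acetate, (2S)-oxiran-2-ylmethyl acetate | CC(=O)OC[C@@H]1CO1
A1 | alternative 1 | (R)-4-benzyl-3-[(2E,8E,10E)-3,7,7-trimethyldodeca-2,8,10-trienoyl]oxazolidin-2-one | O=C(/C=C(\C)CCCC(C)(C)/C=C/C=C/C)N1C(=O)OC[C@H]1Cc1ccccc1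
A2 | alternative 1 | trans-fused cycloadduct, N-acyl (R)-4-benzyloxazolidin-2-one of ent-drim-6-en-11-oic acid | O=C(N3C(=O)OC[C@H]3Cc4ccccc4)[C@@H]1[C@H](C)C=C[C@@H]2C(C)(C)CCC[C@@]12C
A3 | alternative 2 | 15-(tert-butyldimethylsilyloxy)-8,9-seco-ent-labdane-8,9-dione | CC(=O)CC[C@@H]1C(C)(C)CCC[C@@]1(C)C(=O)CC[C@@H](C)CCO[Si](C)(C)C(C)(C)C
A4 | alternative 2 | ent-labd-8-en-15-ol tert-butyldimethylsilyl ether | CC(C)(C)[Si](C)(C)OCC[C@H](C)CCC1=C(C)CC[C@@H]2C(C)(C)CCC[C@@]12C
A5 | alternative 3 | (3aR,7aR)-4,4,7a-trimethyloctahydro-1H-inden-1-one | O=C1CC[C@@H]2C(C)(C)CCC[C@@]12C
A6 | alternative 3 | (2S,4aR,8aR)-2,5,5,8a-tetramethyloctahydronaphthalen-1(2H)-one | O=C1[C@@H](C)CC[C@@H]2C(C)(C)CCC[C@@]12C
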